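The route rests on seeing the seven-membered ring (C3a, C4, C5, C6, C7, C8, C8a; azulene numbering) as a para-substituted anisole ring plus one extra carbon, C8a, the quaternary centre that carries the angular methyl and is flanked by the C1 oxygen. An intramolecular Büchner reaction of an α-methyl-α-diazoketone therefore closes the cyclopentanone (C8a–C3a bond) and, through norcaradiene opening, expands the benzene ring to the cycloheptatriene in one operation, setting C8a. The precursor is a simple acyclic diazoketone, 2-diazo-5-(4-methoxyphenyl)pentan-3-one. The anisole oxygen becomes the C6 ketone, and the three ring alkenes then direct all remaining oxygenation.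

Key step: step 2

Remark: all bicyclic compounds are numbered as azulenes (C1–C3, C3a, C4–C8, C8a); β is the face of the C8a methyl and α the opposite face; diazoethane is used as a freshly prepared ethereal solution.

Step 1
Reactants: 1 3-(4-methoxyphenyl)propanoic acid
Product: 3 2-diazo-5-(4-methoxyphenyl)pentan-3-one, via mixed anhydride 2 (not isolated)
Conditions: iBuOCOCl, Et3N, THF, −15 °C; then CH3CHN2 (Et2O), −15 to 0 °C
Reagents that add atoms: diazoethane CC=[N+]=[N-]
Why: The mixed carbonic anhydride acylates diazoethane at carbon (Arndt–Eistert-type diazoketone synthesis) and loss of isobutyl carbonate should give the α-methyl-α-diazoketone without touching the anisole ring.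

Step 2
Reactants: 3 2-diazo-5-(4-methoxyphenyl)pentan-3-one
Product: 5 (8aR)-6-methoxy-8a-methyl-3,8a-dihydroazulen-1(2H)-one, via norcaradiene 4 (not isolated)
Conditions: [Cu(MeCN)4]PF6 (5 mol %), (S,S)-tBu-box (6 mol %), NaB[3,5-(CF3)2C6H3]4 (6 mol %), CH2Cl2, 40 °C, slow addition of 3
Reagents that add atoms: none
Why: Loss of N2 gives a copper carbenoid at the future C8a that adds across the ipso/ortho π-bond (C3a=C8) of the anisole ring (intramolecular Büchner reaction), and the resulting norcaradiene 4 opens by thermal 6π disrotatory electrocyclisation, so that the benzene ring is expanded by the carbenoid carbon to the cycloheptatriene. The closest known reaction type is the intramolecular aromatic cycloaddition of 1-diazo-4-arylbutan-2-ones and their 1-alkyl homologues to 3,4-dihydroazulen-1(2H)-ones. The five-membered ring closes by C8a–C3a bond formation through the five-atom tether (cyclopropanation), and the seven-membered ring arises by cleavage of the C3a–C8 cyclopropane bond (ring expansion of the six-membered carbocycle by one carbon). The single new stereocentre, quaternary C8a, is set under catalyst control by the chiral bis(oxazoline)–copper carbenoid, which selects one of the two enantiotopic ipso/ortho bonds; the ligand antipode is taken if the opposite sense is induced. The step needs aromatic addition to win over 1,2-hydride shift of the methyl carbenoid and over C–H insertion, which the electron-rich para-methoxy ring, the favourable five-membered tether and slow addition of 3 should secure.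

Step 3
Reactants: 5 (8aR)-6-methoxy-8a-methyl-3,8a-dihydroazulen-1(2H)-one
Product: 6 (8aR)-6,6-ethylenedioxy-8a-methyl-2,3,5,6-tetrahydroazulen-1(8aH)-one
Conditions: HOCH2CH2OH, PPTS (cat.), CH2Cl2, 4 Å MS, 0 °C to rt
Reagents that add atoms: ethylene glycol OCCO
Why: Acid-catalysed alcoholysis of the methyl enol ether (transketalisation): kinetic protonation at C5, the α-carbon of the dienol ether, gives the C6 oxocarbenium ion that ethylene glycol traps as the dioxolane, leaving C3a=C4 and C7=C8 unconjugated and creating no stereocentre.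

Step 4
Reactants: 6 (8aR)-6,6-ethylenedioxy-8a-methyl-2,3,5,6-tetrahydroazulen-1(8aH)-one
Product: 7 (1S,8aR)-alcohol (1α-OH, trans to the 8a-methyl)
Conditions: (R)-Me-CBS (0.5 equiv), catecholborane, toluene, −78 °C; MeOH, aq. NaOH work-up
Reagents that add atoms: none
Why: Corey–Bakshi–Shibata reduction: the oxazaborolidine differentiates the quaternary C8a (large) from C2H2 (small) and should deliver hydride to the β face under reagent control, giving the (1S)-alcohol trans to the angular methyl.

Step 5
Reactants: 7 (1S,8aR)-alcohol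
Product: 9 1α-hydroxy-3-ketone (enone conjugated with C3a=C4), via allylic alcohol 8 (not isolated)
Conditions: SeO2 (0.5 equiv), tBuOOH, CH2Cl2, rt; then MnO2, CH2Cl2, rt
Reagents that add atoms: tert-butyl hydroperoxide CC(C)(C)OO
Why: SeO2 allylic hydroxylation (ene reaction then [2,3]-sigmatropic shift) occurs at the CH2 attached to the more substituted alkene carbon (C3, not C5), and MnO2 then oxidises only the allylic alcohol to the enone, so the C3 configuration of 8 is of no consequence.

Step 6
Reactants: 9 1α-hydroxy-3-ketone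
Product: 11 bis-dioxolane alcohol (C3 and C6 ketals; C3a=C4 and C7=C8), via TMS ether 10 (not isolated)
Conditions: TMSOCH2CH2OTMS, TMSOTf (cat.), CH2Cl2, −78 to −30 °C; pyridine; then K2CO3, MeOH, rt
Reagents that add atoms: 1,2-bis(trimethylsilyloxy)ethane C[Si](C)(C)OCCO[Si](C)(C)C
Why: Noyori ketalisation converts the enone into its dioxolane under kinetic conditions without migration of the C3a=C4 bond, the C1 hydroxyl being silylated in passing and freed again by methanolysis.

Step 7
Reactants: 11 bis-dioxolane alcohol
Product: 12 trans-fused 1α,4α-diol (3a-H α)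
Conditions: BH3·THF (3 equiv), THF, 0 °C to rt; then NaOH, H2O2, 0 °C
Reagents that add atoms: hydrogen peroxide OO
Why: Hydroboration–oxidation: BH3 should add syn across the trisubstituted C3a=C4 bond with boron on the less substituted C4 and from the α face opposite the angular methyl, so that 3a-H (trans ring fusion) and the 4α-hydroxyl are set together, while the C7=C8 bond between two fully substituted carbons reacts more slowly.

Step 8
Reactants: 12 trans-fused 1α,4α-diol
Product: 13 4-O-TBS ether
Conditions: TBSCl (1.1 equiv), imidazole, DMF, 0 °C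
Reagents that add atoms: tert-butyldimethylsilyl chloride CC(C)(C)[Si](C)(C)Cl
Why: Silylation with TBSCl/imidazole should be selective for the less hindered C4 hydroxyl over the neopentyl C1 hydroxyl next to the quaternary centre.

Step 9
Reactants: 13 4-O-TBS ether
Product: 14 6-ketone (C7=C8 enone; C3 dioxolane kept)
Conditions: oxalic acid (1 M aq., cat.), THF, 0 °C to rt
Reagents that add atoms: water O
Why: Selective acetal hydrolysis: the C6 dioxolane is allylic and ionises to a conjugated oxocarbenium ion, so it should cleave much faster than the saturated C3 dioxolane and release the enone.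

Step 10
Reactants: 14 6-ketone
Product: 15 7α,8α-epoxy-6-ketone
Conditions: tBuOOH, DBU, CH2Cl2, 0 °C to rt
Reagents that add atoms: tert-butyl hydroperoxide CC(C)(C)OO
Why: Nucleophilic (Weitz–Scheffer) epoxidation: the peroxide anion should add to C8 from the α face, opposite the adjacent angular methyl and guided by the free 1α-hydroxyl, and ring closure gives the 7α,8α-epoxide.

Step 11
Reactants: 15 7α,8α-epoxy-6-ketone
Product: 16 6-methylene-7α,8α-epoxide (vinyl epoxide)
Conditions: Ph3PCH3Br, KN(SiMe3)2, THF, 0 °C; then 15, −78 to 0 °C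
Reagents that add atoms: methyltriphenylphosphonium bromide C[P+](c1ccccc1)(c1ccccc1)c1ccccc1.[Br-]
Why: Wittig methylenation of the epoxy ketone gives the exocyclic alkene and supplies the carbon that becomes the C6 methyl, without touching a stereocentre.

Step 12
Reactants: 16 6-methylene-7α,8α-epoxide
Product: 17 6-methyl-6-ene-1α,8α-diol (C3 dioxolane, 4α-OTBS)
Conditions: SmI2 (3 equiv), MeOH, THF, −78 °C
Reagents that add atoms: none
Why: SmI2 reduction of the vinyl epoxide: electron transfer cleaves the allylic C7–O bond and the allylsamarium is protonated at the exocyclic carbon (formal SN2' reduction), which should give the C6 methyl, the C6=C7 alkene and the 8α-alcohol with its C8–O bond untouched.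

Step 13
Reactants: 17 6-methyl-6-ene-1α,8α-diol
Product: 18 3-ketone
Conditions: PPTS, acetone/H2O (10:1), 55 °C
Reagents that add atoms: water O
Why: Acetal hydrolysis of the remaining saturated dioxolane with a weak acid frees the C3 ketone while the TBS ether, the allylic alcohol and the C3a stereocentre should stay unchanged.

Step 14
Reactants: 18 3-ketone
Product: 19 3β-hydroxy-3α-isopropyl triol
Conditions: iPrMgCl (6 equiv), CeCl3, THF, −78 to −20 °C
Reagents that add atoms: isopropylmagnesium chloride CC(C)[Mg]Cl
Why: Organocerium 1,2-addition (non-basic, suppresses enolisation and β-hydride reduction): isopropyl should add from the α face, anti to the C4-bearing ring branch on C3a and to the angular methyl, giving the 3β-hydroxy-3α-isopropyl centre.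

Step 15
Reactants: 19 3β-hydroxy-3α-isopropyl triol
Product: 20 6α,7α-epoxide
Conditions: VO(acac)2 (5 mol %), tBuOOH, CH2Cl2, 0 °C to rt
Reagents that add atoms: tert-butyl hydroperoxide CC(C)(C)OO
Why: Hydroxyl-directed epoxidation: the allylic 8α-hydroxyl binds vanadium and delivers the oxidant to the same face of C6=C7, which should give the cis-epoxy alcohol with the 6α,7α-epoxide and the 6β-methyl.

Step 16
Reactants: 20 6α,7α-epoxide
Product: 21 1α,8α-diacetate
Conditions: Ac2O, pyridine, DMAP (cat.), CH2Cl2, rt
Reagents that add atoms: acetic anhydride CC(=O)OC(C)=O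
Why: DMAP-catalysed acetylation esterifies the two secondary hydroxyls at C1 and C8, while the hindered tertiary C3 hydroxyl should not be acylated under these conditions.

Step 17
Reactants: 21 1α,8α-diacetate
Product: 22 4α-alcohol
Conditions: HF·pyridine, pyridine, THF, 0 °C to rt
Reagents that add atoms: none
Why: Fluoride-mediated desilylation under weakly acidic, buffered conditions cleaves the Si–O bond so that the acetates should not migrate and the epoxide should stay closed.

Step 18
Reactants: 22 4α-alcohol
Product: 23 CNP0170993.1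
Conditions: angelic acid, 2,4,6-trichlorobenzoyl chloride, Et3N, toluene, rt; then 22, toluene, 80 °C
Reagents that add atoms: angelic acid C/C=C(/C)C(=O)O
Why: Yamaguchi-type esterification: the C4 hydroxyl attacks the unhindered angeloyl carbonyl of the mixed anhydride, and the absence of a nucleophilic amine catalyst should avoid isomerisation of the (Z)-2-methylbut-2-enoate to the tiglate, the tertiary hydroxyl remaining free.

Compound list

1 | 3-(4-methoxyphenyl)propanoic acid | OC(=O)CCc1ccc(OC)cc1 | starting material
2 | isobutyl carbonic 3-(4-methoxyphenyl)propanoic anhydride | CC(C)COC(=O)OC(=O)CCc1ccc(OC)cc1 | intermediate (not isolated)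
3 | 2-diazo-5-(4-methoxyphenyl)pentan-3-one | CC(=[N+]=[N-])C(=O)CCc1ccc(OC)cc1 | intermediate
4 | norcaradiene tautomer of 5 (cyclopropane C3a–C8–C8a; 8a-methyl syn to the cyclohexadiene ring) | C[C@]12C(=O)CC[C@]13C=CC(OC)=C[C@H]23 | intermediate (not isolated)
5 | (8aR)-6-methoxy-8a-methyl-3,8a-dihydroazulen-1(2H)-one (C3a=C4, C5=C6, C7=C8) | C=1C=C(OC)C=C[C@@]2(C)C(=O)CCC12 | intermediate
6 | (8aR)-6,6-ethylenedioxy-8a-methyl-2,3,5,6-tetrahydroazulen-1(8aH)-one (C3a=C4, C7=C8) | C=1CC2(OCCO2)C=C[C@@]3(C)C(=O)CCC13 | intermediate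
7 | (1S,8aR)-6,6-ethylenedioxy-8a-methyl-1,2,3,5,6,8a-hexahydroazulen-1-ol (1α-OH) | C=1CC2(OCCO2)C=C[C@@]3(C)[C@@H](O)CCC13 | intermediate
8 | 3-hydroxy derivative of 7 (allylic alcohol, C3 epimers) | C=1CC2(OCCO2)C=C[C@@]3(C)[C@@H](O)CC(O)C13 | intermediate (not isolated)
9 | 1α-hydroxy-6,6-ethylenedioxy-8a-methyl 3-ketone (enone, C3a=C4; C7=C8) | C=1CC2(OCCO2)C=C[C@@]3(C)[C@@H](O)CC(=O)C13 | intermediate
10 | 1-O-trimethylsilyl ether of 11 | C=1CC2(OCCO2)C=C[C@@]3(C)[C@@H](O[Si](C)(C)C)CC4(OCCO4)C13 | intermediate (not isolated)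
11 | 3,3:6,6-bis(ethylenedioxy)-8a-methyl 1α-alcohol (C3a=C4, C7=C8) | C=1CC2(OCCO2)C=C[C@@]3(C)[C@@H](O)CC4(OCCO4)C13 | intermediate
12 | trans-fused 1α,4α-diol, 3a-H α, 8a-Me β, bis-dioxolane, C7=C8 | O[C@H]1CC2(OCCO2)C=C[C@@]3(C)[C@@H](O)CC4(OCCO4)[C@H]13 | intermediate
13 | 4α-O-TBS ether of 12 | CC(C)(C)[Si](C)(C)O[C@H]1CC2(OCCO2)C=C[C@@]3(C)[C@@H](O)CC4(OCCO4)[C@H]13 | intermediate
14 | 6-ketone (C7=C8 enone), 1α-OH, 4α-OTBS, C3 dioxolane | CC(C)(C)[Si](C)(C)O[C@H]1CC(=O)C=C[C@@]2(C)[C@@H](O)CC3(OCCO3)[C@H]12 | intermediate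
15 | 7α,8α-epoxy-6-ketone | CC(C)(C)[Si](C)(C)O[C@H]1CC(=O)[C@H]2O[C@H]2[C@@]3(C)[C@@H](O)CC4(OCCO4)[C@H]13 | intermediate
16 | 6-methylene-7α,8α-epoxide | CC(C)(C)[Si](C)(C)O[C@H]1CC(=C)[C@H]2O[C@H]2[C@@]3(C)[C@@H](O)CC4(OCCO4)[C@H]13 | intermediate
17 | 6-methyl-6-ene-1α,8α-diol, 4α-OTBS, C3 dioxolane | CC(C)(C)[Si](C)(C)O[C@H]1CC(C)=C[C@@H](O)[C@@]2(C)[C@@H](O)CC3(OCCO3)[C@H]12 | intermediate
18 | 3-ketone (1α,8α-diol, 4α-OTBS, C6=C7) | CC(C)(C)[Si](C)(C)O[C@H]1CC(C)=C[C@@H](O)[C@@]2(C)[C@@H](O)CC(=O)[C@H]12 | intermediate
19 | 3β-hydroxy-3α-isopropyl-1α,8α-diol, 4α-OTBS, C6=C7 | CC(C)(C)[Si](C)(C)O[C@H]1CC(C)=C[C@@H](O)[C@@]2(C)[C@@H](O)C[C@@](O)(C(C)C)[C@H]12 | intermediate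
20 | 6α,7α-epoxy-1α,3β,8α-triol, 6β-Me, 4α-OTBS | CC(C)(C)[Si](C)(C)O[C@H]1C[C@@]2(C)O[C@H]2[C@@H](O)[C@@]2(C)[C@@H](O)C[C@@](O)(C(C)C)[C@H]12 | intermediate
21 | 1α,8α-diacetate of 20 | CC(C)(C)[Si](C)(C)O[C@H]1C[C@@]2(C)O[C@H]2[C@@H](OC(C)=O)[C@@]2(C)[C@@H](OC(C)=O)C[C@@](O)(C(C)C)[C@H]12 | intermediate
22 | 4α-alcohol (1α,8α-diacetoxy-6α,7α-epoxy-3β-hydroxy-3α-isopropyl) | O[C@H]1C[C@@]2(C)O[C@H]2[C@@H](OC(C)=O)[C@@]2(C)[C@@H](OC(C)=O)C[C@@](O)(C(C)C)[C@H]12 | intermediate
23 | CNP0170993.1: 1α,8α-diacetoxy-4α-angeloyloxy-6α,7α-epoxy-3β-hydroxy-3α-isopropyl-6β,8aβ-dimethyl-decahydroazulene (3a-H α) | C/C=C(/C)C(=O)O[C@H]1C[C@@]2(C)O[C@H]2[C@@H](OC(C)=O)[C@@]2(C)[C@@H](OC(C)=O)C[C@@](O)(C(C)C)[C@H]12 | target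

Total step count: 18. Longest linear sequence: 18 steps (fully linear from 1).

Steps most likely to fail

Step 2. The chiral copper carbenoid may discriminate poorly between the two enantiotopic ipso/ortho bonds, or the methyl carbenoid may be drained by 1,2-hydride shift. The fallback sets out from 3 and replaces asymmetric catalysis by a reagent-controlled resolution. Rh2(OAc)4 (1 mol %) in refluxing CH2Cl2 should give the racemic azulenone F1. Glycol/PPTS as in step 3 gives the racemic ketal ketone F2. Reduction with (R)-Me-CBS/catecholborane as in step 4 then turns the two enantiomers into two diastereomeric (1S)-alcohols, 7 and the (1S,8aS)-alcohol F3 (hydroxyl cis to the angular methyl), which are separated by chromatography. The route is rejoined at 7.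

Step 7. Hydroboration of the hindered C3a=C4 bond may be slow enough for borane to attack C7=C8, or addition may take place from the β face and give the cis-fused diol. The fallback sets out from 9 and introduces oxygen at C4 and hydrogen at C3a separately. Nucleophilic epoxidation (tBuOOH, DBU) of the C3a=C4 enone from the α face should give the epoxy ketone F4. SmI2/MeOH at −90 °C cleaves the C3a–O bond, and protonation of the samarium enolate anti to the angular methyl should give the β-hydroxy ketone F5 (4α-OH, 3a-H α). Ketalisation of F5 under the conditions of step 6 passes through the bis-TMS ether F6 and, after methanolysis, comes back to the route at 12.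

Step 14. The bulky secondary organometallic may enolise or reduce the hindered ketone instead of adding, or facial control may erode. The fallback sets out from 18 and builds the isopropyl group in two stages. 2-Propenylmagnesium bromide/CeCl3 adds the smaller sp2 nucleophile from the α face to give the isopropenyl carbinol F7. Hydrogenation with RhCl(PPh3)3/H2, selective for the 1,1-disubstituted alkene over the trisubstituted ring alkene, then gives 19, where the route is rejoined.

Further compounds

F1 | step 2 | racemic 6-methoxy-8a-methyl-3,8a-dihydroazulen-1(2H)-one | CC12C=CC(OC)=CC=C1CCC2=O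
F2 | step 2 | racemic 6,6-ethylenedioxy-8a-methyl-2,3,5,6-tetrahydroazulen-1(8aH)-one | CC12C=CC3(OCCO3)CC=C1CCC2=O
F3 | step 2 | (1S,8aS)-alcohol (1-OH cis to the 8a-methyl) | C=1CC2(OCCO2)C=C[C@]3(C)[C@@H](O)CCC13
F4 | step 7 | 3a,4-α-epoxy-3-ketone (1α-OH, C6 dioxolane, C7=C8) | O1[C@H]2CC3(OCCO3)C=C[C@@]4(C)[C@@H](O)CC(=O)[C@]124
F5 | step 7 | trans-fused 1α,4α-dihydroxy-3-ketone (3a-H α, C6 dioxolane, C7=C8) | O[C@H]1CC2(OCCO2)C=C[C@@]3(C)[C@@H](O)CC(=O)[C@H]13
F6 | step 7 | 1,4-bis-O-trimethylsilyl ether of 12 | C[Si](C)(C)O[C@H]1CC2(OCCO2)C=C[C@@]3(C)[C@@H](O[Si](C)(C)C)CC4(OCCO4)[C@H]13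
F7 | step 14 | 3β-hydroxy-3α-isopropenyl analogue of 19 | CC(C)(C)[Si](C)(C)O[C@H]1CC(C)=C[C@@H](O)[C@@]2(C)[C@@H](O)C[C@@](O)(C(C)=C)[C@H]12
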